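Each flask holds 0.40 M of starting material, and the amounts that matter are how much of it has met the coupling partner and how much of that has taken a second partner to become bis adduct.

| flask | starting material | coupling partner | remark | time |
|---|---|---|---|---|
| Monday's | 0.40 M | 0.33 M | run made earlier |  |
| Saturday's | 0.40 M | 1.1 M | run made earlier |  |
| midnight | 0.40 M | 0.400 M |  | 6.0 d |
| summer | 0.40 M | 1.20 M |  | 6.0 d |
| autumn | 0.40 M | 1.60 M |  | 6.0 d |

- Monday's (time / d: bis adduct / %, starting material / %): 0.625: 2.1, 82.6; 1.25: 5.4, 70.6; 1.67: 7.4, 64.1; 2.50: 10.2, 56.1; 3.00: 12.4, 53.0; 4.00: 14.5, 48.2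
- Saturday's (time / d: bis adduct / %, starting material / %): 0.625: 15.1, 49.9; 1.25: 34.0, 29.0; 1.67: 41.3, 22.0; 2.50: 49.8, 14.0; 3.00: 53.1, 11.8; 4.00: 55.3, 6.6

(readings scatter by 0.5 percentage points)

1. final bis adduct, as a percentage of the starting material charged, for each flask in turn (midnight, summer, autumn)

- the numbers in the tables scatter with a standard deviation of 0.5 percentage points
- a reading or a percentage of bis adduct counts all its forms, free or not
- a reading of starting material is of its free form alone

I take the rate constant k of the first step (rate = k × starting material × partner) in two ways, from the first reading of Monday's run and from that of Saturday's. With partner held at its charge, Monday's gives 1.07 × 10⁻⁵ M⁻¹ s⁻¹ and Saturday's 1.17 × 10⁻⁵ M⁻¹ s⁻¹. Then I put that answer back: as a rough estimate I take the partner lost so far as the starting material gone plus the bis adduct formed, so I use the mean partner over the interval and go round once more. Monday's now gives 1.22 × 10⁻⁵ M⁻¹ s⁻¹ and Saturday's 1.33 × 10⁻⁵ M⁻¹ s⁻¹, so they still part, Saturday's being higher. A reading counts free starting material, so anything that holds it without reacting looks like reaction, and Saturday's first reading carries more bis adduct, 15.1 % against 2.1 %. I suspect Saturday's and keep Monday's k.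

From it I carry τ, the time in which partner at its charged concentration halves the free starting material, a pseudo-first-order half-life. For the summer flask τ is 0.550 d. Going round again with the partner that remains if every starting material takes two, 0.400 M, about 8.03 % of the starting material is left in the summer flask after 6.0 d. The first step there is largely through, yet Saturday's bis adduct flattens at 55.3 % with starting material at 6.6 %. I therefore expect the summer flask near that reading, and the autumn flask close to it.

The forecast gives 24 %, 64 % and 70 %, reading the stall as “bis adduct sequestering mono”.

The flasks give 20.2 %, 54.0 % and 55.0 %.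

    starting material + coupling partner → mono adduct (k = 1.20 × 10⁻⁵ M⁻¹ s⁻¹)
    coupling partner + mono adduct → bis adduct (k = 1.60 × 10⁻⁵ M⁻¹ s⁻¹)
    bis adduct ⇌ isomer of the product (K = 1.70, k = 2.10 × 10⁻⁶ s⁻¹)
    starting material + bis adduct ⇌ idle adduct, settled at all times (K = 1.90 M⁻¹)

In the summer flask 6.0 d holds 10.9 spans of τ, and 95.5 % of the starting material has passed the first step, yet bis adduct ends at 54.0 %. The main reason is its reaction to the isomer of the product: the same summer run without that reaction gives 90.0 %. In the autumn flask τ shortens to 0.412 d, and starting material falls to 0.809 %, but bis adduct ends at 55.0 % beside 42.7 % of isomer of the product.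

The numbers in the tables are simulated with constants of no real substance; noise was put on by code.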